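The data were generated by integration for substances that don't exist, noise included.

The question is what share of the electrophile has reacted after 2.0 min at three charges of free base, so I first ask whether free base touches that share at all.

| flask | electrophile | nucleophile | free base | remark | time |
|---|---|---|---|---|---|
| theta | 0.010 M | 0.020 M | 8.8 mM | run made earlier |  |
| epsilon | 0.010 M | 0.020 M | 18 mM | run made earlier |  |
| north-east | 0.010 M | 0.0200 M | 14.0 mM |  | 2.0 min |
| north | 0.010 M | 0.0200 M | 10.0 mM |  | 2.0 min |
| south | 0.010 M | 0.0200 M | 8.00 mM |  | 2.0 min |

| run | time / s | electrophile / % | target / % |
|---|---|---|---|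
| theta | 15.0 | 26.0 | 21.3 |
| theta | 30.0 | 17.7 | 28.6 |
| theta | 40.0 | 14.7 | 32.0 |
| theta | 60.0 | 14.5 | 33.3 |
| theta | 80.0 | 13.5 | 36.2 |
| epsilon | 10.0 | 34.4 | 19.8 |
| epsilon | 12.0 | 30.4 | 19.8 |
| epsilon | 20.0 | 21.8 | 23.8 |
| epsilon | 30.0 | 18.1 | 25.3 |
| epsilon | 50.0 | 14.7 | 27.3 |
| epsilon | 80.0 | 14.4 | 26.8 |

(scatter of a reading: 1 percentage point)

- what has gone from electrophile into another species counts as reacted, even if it can come back

- part of the electrophile that has reacted at the end, north-east
- part of the electrophile that has reacted at the end, north
- part of the electrophile that has reacted at the end, south
- what raising the concentration of free base from its lowest to its highest value here does to the part of the electrophile that has reacted (changes below 5 percentage points count as none) (it falls / no change / it rises)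

At 30.0 s the theta run holds 17.7% of the electrophile and the epsilon run 18.1%, about the same with twice the free base, so I expect the three flasks to agree. But the electrophile then nearly stops falling: at 60.0 s theta shows 14.5% beside 33.3% target, and the rest is unread. So I picture a pool, whatever is not read as target in theta, of which free electrophile is a steady share, 21.7% as read there.

Between 15.0 s and 30.0 s theta gains 7.3 percentage points of target. Replacing the theta electrophile curve by its mean, 21.8%, gives a pseudo-first-order constant, read there, of 1.34 min⁻¹. Multiplied by the share, this gives 0.291 min⁻¹: the drain constant, the fraction of the pool passing to target per unit time. Holding both fixed, free electrophile is then the share divided by exp(drain constant × time), so I reckon 87.8% reacted in each flask.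

The forecast says 86%, 86% and 86.5%, each below my figure, and trend no change; of free base it says: “It therefore seems to act after the electrophile has been consumed, or on the branching between products, rather than on consumption itself.”

The flasks give 88.7%, 88.7% and 88.7%, a change of 0 points, so the trend is no change.

    electrophile + nucleophile → acid set free + target (k = 1.70 M⁻¹ s⁻¹)
    nucleophile + acid set free ⇌ protonated nucleophile, settled at all times (K = 3.60 × 10⁵ M⁻¹)
    acid set free + free base ⇌ salt of the base (K = 57000 M⁻¹, k = 30.0 M⁻¹ s⁻¹)
    free base + target → over-reaction product (k = 0.550 M⁻¹ s⁻¹)
    electrophile ⇌ dormant form (K = 2.70, k = 0.0920 s⁻¹)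

In north at 0.379 min, the step to target takes electrophile more slowly than the forward step to the dormant form, by a ratio of 0.27, and at 2.00 min that forward step has a half-life of 0.13 min, short against the run. The dormant form, the electrophile's resting state, holds 34.6% in north at the end, more than the 11.3% of free electrophile.

For the neighbour of north with 0.050 M of nucleophile, the drain constant scaled by the nucleophile charge is 0.726 min⁻¹, which gives 94.9% reacted. That neighbour gives 97.0%.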